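The runs were computed with made-up constants; the scatter is artificial.

Count what the reagent does to itself before counting what it does to the starting material. I work in fractions of the charge.

| flask | starting material | reagent | temperature | remark | time |
|---|---|---|---|---|---|
| grey | 20 mM | 1.05 equiv | 0 °C | run made earlier |  |
| red | 20 mM | 2.1 equiv | 0 °C | run made earlier |  |
| epsilon | 20 mM (fed, over 8.0 h) | 1.05 equiv | 0 °C | all else is in the flask from the start; the feed brings no volume worth counting | 20 h |
| zeta | 20 mM | 1.05 equiv (fed, over 8.0 h) |  | the addition at −40 °C, then warmed to 0 °C; the feed brings no volume worth counting | 20 h |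
| theta | 20 mM | 1.05 equiv |  | everything together at the start at −40 °C, warmed to 0 °C at 8.0 h | 20 h |
| eta | 20 mM | 1.05 equiv (fed, over 8.0 h) | 0 °C | all else is in the flask from the start; the feed brings no volume worth counting | 20 h |
| delta | 20 mM | 1.05 equiv (in portions, 5, over 8.0 h) | 0 °C | first portion at the start, last at 8.0 h | 20 h |

| run | time / h | side product / % | target / % |
|---|---|---|---|
| grey | 2.00 | 6.5 | 73.6 |
| grey | 4.00 | 9.8 | 81.4 |
| grey | 6.00 | 9.7 | 82.1 |
| grey | 8.00 | 10.0 | 83.4 |
| grey | 10.0 | 10.2 | 82.9 |
| grey | 12.0 | 12.4 | 84.7 |
| red | 0.667 | 0.5 | 79.5 |
| red | 1.33 | 2.0 | 90.9 |
| red | 2.00 | 1.2 | 93.3 |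
| red | 2.50 | 3.2 | 94.9 |
| red | 3.00 | 2.0 | 94.8 |
| red | 4.00 | 3.4 | 96.0 |

(standard deviation of a reading: 1 percentage point)

- the earlier runs do not show what temperature does; that part of a forecast is a guess
- a reading or a percentage of target counts all its forms, free or not

- the flask that comes out highest in amount of side product, in percent of the starting material charged; "all alike" if 1.5 percentage points covers them all (epsilon / zeta / theta / eta / delta / all alike)
- amount of side product at the end, in percent of the starting material charged, epsilon
- amount of side product at the end, in percent of the starting material charged, zeta
- amount of side product at the end, in percent of the starting material charged, theta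
- amount of side product at the end, in percent of the starting material charged, eta
- amount of side product at the end, in percent of the starting material charged, delta

1. The grey readings level off. At 10.0 h they leave 6.9 percentage points of the starting material outside the products, and bookkeeping on target leaves 0.221 of reagent, yet the target readings hardly move. So I take it that the reagent has a hidden loss, and I assume it is second order in reagent.

2. I take reagent and starting material in grey to fall together and that remainder of reagent as lost, so loss per target gives a selectivity factor, read as 0.267. The red run's first reading, through the second-order law, gives a rate constant times charge, read as 1.51 h⁻¹.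

3. I fold these into N = 3.38, the feed time counted in first half-lives of the reagent's self-loss. By this law, reagent left alone falls to 0.228 of itself over the feed.

4. In my reckoning for epsilon, target forms until the starting material fed equals the reagent surviving self-loss, taken as if left alone. They meet at a fraction 0.429 of the feed, and this is also my estimate of target.

5. Red's last readings of side product over target give a first-order loss, read as 0.0814 h⁻¹. Applied to what epsilon is fed after the meeting point, counted from its mean arrival, it gives an estimated side product of 39.3%.

6. One number is not enough. In eta and delta, starting material waits instead; I take its mean fraction over the feed as 0.5, which gives an estimate of 32.5%, less than my estimate for epsilon. The earlier runs do not show what temperature does, so for zeta and theta I guess grey's last reading, 12.4%. My highest flask is epsilon.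

The forecast names eta, with epsilon 10.5%, zeta 12%, theta 11.5%, eta 26% and delta 24.5%; of epsilon it says, under two of its models, “slow feed of starting material gives about the same as batch”.

Epsilon comes out highest, at 37.0%, against zeta 11.5%, theta 11.5%, eta 27.8% and delta 27.4%.

    starting material + reagent → target (k = 103 L mol⁻¹ h⁻¹, Ea = 51.0 kJ mol⁻¹)
    starting material → side product (k = 0.0752 h⁻¹, Ea = 82.0 kJ mol⁻¹)
    2 reagent → homo dimer (k = 12.7 L mol⁻¹ h⁻¹, Ea = 51.0 kJ mol⁻¹)
    crystals ⇌ target, rate k4*(cs4 - [target]) while solid is left; crystals form when [target] > cs4 (solubility = 9.00 mM, k = 10.3 h⁻¹)
    (constants at 0 °C)

In epsilon at 20.0 h, homo dimer stands at 5.91 mM, which holds reagent equal to 0.591 of the starting material charged. Target is 45.9%, against the 42.9% that N of 3.38 gave.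

For the neighbour of epsilon, the same flask with 0.420 equiv, N scales to 1.35, and the meeting point falls at 29.9%. That flask gives target 28.9% and side product 48.8%.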